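The rate constants are made up; the rest is arithmetic.

**One step.** In a one-step world J and L share the charge by their constant and stop, with 0.174 M of L. The flask as it stands is this:

    J ⇌ L (K1 = 1.39, k1 = 5.56 × 10⁻⁴ s⁻¹)
    J ⇌ E (K2 = 3.1, k2 = 6.21 × 10⁻⁶ s⁻¹)
    2 J → J2 (k3 = 1.77 × 10⁻⁵ M⁻¹ s⁻¹)
    G ⇌ L, rate k4*(cs4 - [L]) while solid is left; crystals form when [L] > cs4 (cs4 = 0.13 M, k4 = 4.70 × 10⁻⁴ s⁻¹)

- beta: J 0.30 M; time 48 h
- epsilon: J 0.30 M; time 96 h

- which of the two there is more of at the end, beta (E / L)
- which of the two there is more of at the end, epsilon (E / L)
- amount of L at the end, in percent of the J charged, beta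
- amount of L at the end, in percent of the J charged, epsilon

- percentages count the J that a species holds: one J2 counts as two
- L is meant together with its G
- a doubled species enters its step squared and goes two at a time
- solid, in amounts per volume of the solution: G
- run time (beta): 48 h

**Your hunch.** You guessed that crystals hold L at its solubility for a while; trust that, then reckon how long it lasts. Set the one-step figure beside the solubility 0.13 M: it stands higher, so crystals form. Compare the half-life of J by step 1, 0.35 h, with 31 h by step 2: it is far shorter, so treat J and L as a pre-equilibrium. While crystals stand, J then sits at the solubility over the first constant, 0.0935 M.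

**The drain.** From that level of J, work out 0.00321 M h⁻¹, step 2 forward plus step 3 at two J a turn. Call this the drain: the amount per hour leaving J, L and G for E and J2 while crystals stand. Crystals last until J and L hold 0.224 M, which takes 23.9 h. Watch for that moment.

**First pass.** After it, let J and L fall together, exponentially, at the drain over that pool. Beta ends with J at 0.0662 M, epsilon with J at 0.0332 M.

**Second pass.** Put those back in. Use the mean J of the stretch, reckon E by step 2 forward, which gives 0.0930 M in beta and 0.152 M in epsilon, and let the mean E return over its constant. J and L together then end at 0.173 M in beta and 0.137 M in epsilon. Give L its share of these: 33.6% in beta, 26.5% in epsilon. My reckoning puts L ahead in beta and E ahead in epsilon.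

**The forecast.** The forecast, lower than mine for epsilon, says L with 33.8% of L in beta and E with 23.9% of L in epsilon, since “the slow drain to E and J2 uses up those crystals”.

**The run.** Beta gives 33.3% of L against 26.5% of E; epsilon gives 23.3% of L against 36.4% of E. Beta held G at 1.51% at 24.0 h and 0% at 48.0 h. At the drain, that remainder lasts 1.42 h more. Now take the flask like beta but charged with 0.51 M of J: subtract the pool and the drain over 48 h from its charge, and 25.9% of that charge remains as crystals, where the run shows G at 27.2%.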